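**Retrosynthetic overview**
1. Auranetin ⇒ 3-hydroxy-6,7,8,4'-tetramethoxyflavone, by O-methylation of the 3-OH as the last step.
2. Flavonol ⇒ (E)-2'-hydroxy-3',4',5',4-tetramethoxychalcone, by oxidative cyclisation that makes O1–C2 and C3–O.
3. Chalcone ⇒ 2'-hydroxy-3',4',5'-trimethoxyacetophenone + 4-methoxybenzaldehyde, by a crossed aldol condensation. This is the key C–C bond (future C2–C3).
4. Acetophenone ⇒ chelation-directed mono-demethylation ⇐ Friedel–Crafts acetylation of symmetric 1,2,3,4-tetramethoxybenzene ⇐ 2,3,4-trimethoxybenzaldehyde (Dakin oxidation, then methylation).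
5. Ring order: rings A and B are bought as arenes. Ring C (the pyranone) is the only ring built, in step 6.

Assumption: auranetin has no stereocentre or stereoaxis, so it is achiral and the given structure is one species. No enantiocontrol is needed, and the transient stereocentres in 9 and 11 are erased within the same steps.

**Step 1**
Reactants: 1 2,3,4-trimethoxybenzaldehyde
Product: 3 2,3,4-trimethoxyphenol, via 2,3,4-trimethoxyphenyl formate 2 (not isolated)
Conditions: 30% aq H2O2 (1.3 equiv), conc. H2SO4 (cat.), MeOH, rt, 16 h
Reagents that add atoms: hydrogen peroxide, OO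
Why: In this acid-catalysed Dakin (Baeyer–Villiger-type) oxidation the aryl group, activated by ortho- and para-OMe donors, migrates from carbon to oxygen in the perhydrate adduct, and MeOH transesterifies the labile formate 2 in the same pot.

**Step 2**
Reactants: 3 2,3,4-trimethoxyphenol
Product: 4 1,2,3,4-tetramethoxybenzene
Conditions: MeI (1.5 equiv), K2CO3 (2 equiv), acetone, reflux, 6 h
Reagents that add atoms: iodomethane (MeI), CI
Why: This Williamson ether synthesis (SN2 of the phenoxide on MeI) gives a twofold-symmetric arene whose two free ring positions are equivalent.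

**Step 3**
Reactants: 4 1,2,3,4-tetramethoxybenzene
Product: 5 2',3',4',5'-tetramethoxyacetophenone
Conditions: AcCl (1.2 equiv), SnCl4 (1.5 equiv), CH2Cl2, −10 to 0 °C, 2 h; ice/1 M HCl
Reagents that add atoms: acetyl chloride, CC(=O)Cl
Why: In this Friedel–Crafts acylation symmetry allows only one monoketone, the new acetyl group deactivates the ring towards a second acylation, and the mild Lewis acid at 0 °C spares the aryl methyl ethers (any stray ortho-demethylation only gives 7 early).

**Step 4**
Reactants: 5 2',3',4',5'-tetramethoxyacetophenone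
Product: 7 2'-hydroxy-3',4',5'-trimethoxyacetophenone, via aryloxydichloroborane chelate 6 (not isolated)
Conditions: BCl3 (1.0 M in CH2Cl2, 1.1 equiv), CH2Cl2, −78 to 0 °C, 1.5 h; then ice/1 M HCl
Reagents that add atoms: none
Why: In this chelation-directed aryl methyl ether cleavage BCl3 bridges the ketone oxygen and the adjacent 2'-OMe in a six-membered chelate, chloride removes only that methyl group by SN2, and hydrolysis of 6 frees the hydrogen-bonded phenol.

**Step 5**
Reactants: 7 2'-hydroxy-3',4',5'-trimethoxyacetophenone; 8 4-methoxybenzaldehyde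
Product: 10 (E)-2'-hydroxy-3',4',5',4-tetramethoxychalcone, via racemic aldol adduct 9 (not isolated)
Conditions: 8 (1.1 equiv), KOH (50% aq, 8 equiv), EtOH, rt, 36 h; ice/2 M HCl to pH 3
Reagents that add atoms: none
Why: In this Claisen–Schmidt (intermolecular crossed aldol) condensation the methyl ketone enolate adds to the non-enolisable aldehyde, and E1cB loss of water from 9 removes its stereocentre and gives the thermodynamically favoured E-enone.

**Step 6**
Reactants: 10 (E)-2'-hydroxy-3',4',5',4-tetramethoxychalcone
Product: 12 3-hydroxy-6,7,8,4'-tetramethoxyflavone, via racemic trans-dihydroflavonol 11 (not isolated)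
Conditions: 30% aq H2O2 (5 equiv), NaOH (2 M aq, 5 equiv), MeOH, 0 °C to rt, 6 h; 2 M HCl to pH 3
Reagents that add atoms: hydrogen peroxide, OO
Why: In this Algar–Flynn–Oyamada reaction alkaline H2O2 oxygenates the α-carbon while the phenoxide closes ring C at the β-carbon to give 11, more H2O2 dehydrogenates 11 to the aromatic flavonol and erases both transient stereocentres, and the lack of a 6'-substituent favours six-membered closure over aurone formation.

**Step 7**
Reactants: 12 3-hydroxy-6,7,8,4'-tetramethoxyflavone
Product: 13 auranetin (3,6,7,8,4'-pentamethoxyflavone)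
Conditions: MeI (2 equiv), K2CO3 (3 equiv), acetone, reflux, 8 h
Reagents that add atoms: iodomethane (MeI), CI
Why: This Williamson O-methylation acts on the only free hydroxyl, the acidic enolic 3-OH, so there is no selectivity issue and the product is the achiral target.

**Compound list**
1 | 2,3,4-trimethoxybenzaldehyde | COc1ccc(C=O)c(OC)c1OC | starting material
2 | 2,3,4-trimethoxyphenyl formate (not isolated) | COc1ccc(OC=O)c(OC)c1OC | intermediate
3 | 2,3,4-trimethoxyphenol | COc1ccc(O)c(OC)c1OC | intermediate
4 | 1,2,3,4-tetramethoxybenzene | COc1ccc(OC)c(OC)c1OC | intermediate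
5 | 2',3',4',5'-tetramethoxyacetophenone = 1-(2,3,4,5-tetramethoxyphenyl)ethanone | CC(=O)c1cc(OC)c(OC)c(OC)c1OC | intermediate
6 | (6-acetyl-2,3,4-trimethoxyphenoxy)dichloroborane, ketone oxygen coordinated to boron (not isolated) | CC(=O)c1cc(OC)c(OC)c(OC)c1OB(Cl)Cl | intermediate
7 | 2'-hydroxy-3',4',5'-trimethoxyacetophenone = 1-(2-hydroxy-3,4,5-trimethoxyphenyl)ethanone | CC(=O)c1cc(OC)c(OC)c(OC)c1O | intermediate
8 | 4-methoxybenzaldehyde (p-anisaldehyde) | COc1ccc(C=O)cc1 | starting material
9 | rac-3-hydroxy-1-(2-hydroxy-3,4,5-trimethoxyphenyl)-3-(4-methoxyphenyl)propan-1-one (racemate, no configuration written; not isolated) | COc1ccc(C(O)CC(=O)c2cc(OC)c(OC)c(OC)c2O)cc1 | intermediate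
10 | (E)-1-(2-hydroxy-3,4,5-trimethoxyphenyl)-3-(4-methoxyphenyl)prop-2-en-1-one | COc1ccc(/C=C/C(=O)c2cc(OC)c(OC)c(OC)c2O)cc1 | intermediate
11 | rac-(2R,3R)-3-hydroxy-6,7,8-trimethoxy-2-(4-methoxyphenyl)chroman-4-one (trans; racemate, one enantiomer drawn; not isolated) | COc1ccc([C@@H]2[C@H](C(=O)c3cc(OC)c(OC)c(OC)c3O2)O)cc1 | intermediate
12 | 3-hydroxy-6,7,8-trimethoxy-2-(4-methoxyphenyl)-4H-chromen-4-one | COc1ccc(-c2oc3c(OC)c(OC)c(OC)cc3c(=O)c2O)cc1 | intermediate
13 | auranetin = 3,6,7,8-tetramethoxy-2-(4-methoxyphenyl)-4H-chromen-4-one (achiral) | COc1ccc(-c2oc3c(OC)c(OC)c(OC)cc3c(=O)c2OC)cc1 | target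

**Total step count:** 7
**Longest linear sequence:** 7 steps (1 → 13). Compound 8 is bought and enters at step 5.

**Three steps most likely to fail**

**Step 6 (Algar–Flynn–Oyamada).** Yields are often moderate. The risks are competing aurone formation, oxidative cleavage of the enone, and incomplete dehydrogenation of 11.
The fallback sets out from 10 and comes back at 12, and it separates ring closure from C3 oxygenation. Compound 10 is heated with I2 (10 mol %) in DMSO at 130 °C, which cyclises and dehydrogenates it to 6,7,8,4'-tetramethoxyflavone F1. The C2–C3 double bond of the flavone is then epoxidised with dimethyldioxirane in acetone/CH2Cl2 at 0 °C to give racemic 2,3-epoxy-6,7,8,4'-tetramethoxyflavanone F2. A trace of p-TsOH in CH2Cl2 isomerises this epoxide to flavonol 12.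

**Step 4 (selective demethylation).** Excess BCl3 or too much warming can also cleave the crowded 3'- or 4'-OMe groups. Too little reagent leaves 5 behind.
The fallback sets out from 3 and comes back at 7, and it never cleaves a methyl ether. Compound 3 is acetylated (Ac2O, pyridine, rt) to 2,3,4-trimethoxyphenyl acetate F3. A Fries rearrangement follows in BF3·OEt2/AcOH at 85 °C. The position para to the oxygen is blocked by OMe, so the acetyl group moves to the single free ortho carbon and is trapped as the difluoroboron chelate of the ortho-hydroxyketone F4. Boiling aqueous EtOH hydrolyses this chelate to 7.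

**Step 3 (Friedel–Crafts acetylation).** The vicinal methoxy groups can tie up SnCl4 and slow the acylation. Forcing the reaction risks ether cleavage.
The fallback sets out from 4 and comes back at 5, and it replaces electrophilic substitution with directed ortho-metalation. Compound 4 is treated with n-BuLi/TMEDA in THF at 0 °C to give 2,3,4,5-tetramethoxyphenyllithium F5. This is added at −78 °C to N-methoxy-N-methylacetamide to form the racemic chelated lithium hemiaminal adduct F6. The adduct cannot over-add, and it collapses to ketone 5 on quenching with 1 M HCl.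

**Further compounds**
F1 | step 6 | 6,7,8-trimethoxy-2-(4-methoxyphenyl)-4H-chromen-4-one (6,7,8,4'-tetramethoxyflavone) | COc1ccc(-c2cc(=O)c3cc(OC)c(OC)c(OC)c3o2)cc1
F2 | step 6 | racemic 2,3-epoxy-6,7,8,4'-tetramethoxyflavanone (cis-fused oxirane, racemate) | COc1ccc(C23OC2C(=O)c2cc(OC)c(OC)c(OC)c2O3)cc1
F3 | step 4 | 2,3,4-trimethoxyphenyl acetate | CC(=O)Oc1ccc(OC)c(OC)c1OC
F4 | step 4 | (6-acetyl-2,3,4-trimethoxyphenoxy)difluoroborane, ketone oxygen coordinated to boron | CC(=O)c1cc(OC)c(OC)c(OC)c1OB(F)F
F5 | step 3 | 2,3,4,5-tetramethoxyphenyllithium | [Li]c1cc(OC)c(OC)c(OC)c1OC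
F6 | step 3 | lithium 1-[methoxy(methyl)amino]-1-(2,3,4,5-tetramethoxyphenyl)ethanolate (racemate) | [Li]OC(C)(N(C)OC)c1cc(OC)c(OC)c(OC)c1OC
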